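**Plan**

- Retrosynthetic cuts, in order: the two C–O bonds of the O–O bridge (singlet-oxygen [4+2]); then, together, the cyclobutane/six-ring fusion bond C(CH3)–CH and the bond from the ring =CH to the CH3-bearing O–C bridgehead; then the diene σ-bond, the C=C(I) bond and the quaternary C–CH(CH3) bond of an acyclic chain.
- Enabling feature: without the O–O bridge the carbocycle is a bicyclo[4.2.0]octa-2,4-diene, the closed valence tautomer of an all-cis cycloocta-1,3,5-triene. The only sp3 ring atoms of that triene are the pyranone-bearing quaternary carbon and its CH(CH3) neighbour, so an sp2–sp2 ring closure of an acyclic (Z,Z,Z)-triene triggers the 6π closure.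
- Forward order: γ-pyranone → acyclic chain (Claisen) → temporary oxasilepine ring → (Z,Z)-diene and (Z)-iodoalkene → transient eight-membered triene → cyclobutane and cyclohexadiene in the same step → dioxa bridge last.
- Stereochemistry: a CBS-derived carbinol is relayed by a chair Claisen rearrangement into the quaternary carbon and the CH(CH3) centre. These two steer the disrotatory closure (ring fusion) and, through the cyclobutane, the face of O2 addition. Alkene geometries come from ring constraint, syn-silylstannation and Zhao olefination.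

Key step: step 17

Remark: enol ether 9 is assumed to form, and to be purified, as the (E)-isomer (alkoxy group remote from the pyranone); compound 6 is written as its aldehyde tautomer.

**Route**

Step 1
Reactants: 1 methyl 2-methyl-3-oxopentanoate; 2 N-methoxy-N-methylpropanamide
Product: 3 methyl 2,4-dimethyl-3,5-dioxoheptanoate (mixture of diastereomers and enol forms)
Conditions: NaH, THF, 0 °C; n-BuLi, −10 °C; then 2, −78 → 0 °C; aq. NH4Cl
Reagents that add atoms: none
Why: The β-keto ester dianion should be acylated at its γ-carbon by the N-methoxy-N-methylamide (Claisen-type γ-acylation; the chelated tetrahedral intermediate blocks over-addition), and the stereocentres of 3 vanish in step 2.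

Step 2
Reactants: 3 methyl 2,4-dimethyl-3,5-dioxoheptanoate
Product: 4 6-ethyl-4-hydroxy-3,5-dimethyl-2H-pyran-2-one
Conditions: DBU, PhMe, 80 °C; aq. HCl
Reagents that add atoms: none
Why: Base-mediated lactonisation of the C5 enol onto the methyl ester (loss of methanol) should give the 4-hydroxy-2-pyranone.

Step 3
Reactants: 4 6-ethyl-4-hydroxy-3,5-dimethyl-2H-pyran-2-one
Product: 5 2-ethyl-6-methoxy-3,5-dimethyl-4H-pyran-4-one
Conditions: MeOTf, CH2Cl2, rt; aq. NaHCO3
Reagents that add atoms: methyl trifluoromethanesulfonate COS(=O)(=O)C(F)(F)F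
Why: A hard methylating agent should alkylate the lactone carbonyl oxygen, and loss of the proton then gives the α-methoxy-γ-pyranone (O-methylation of a 4-hydroxy-2-pyranone).

Step 4
Reactants: 5 2-ethyl-6-methoxy-3,5-dimethyl-4H-pyran-4-one
Product: 6 2-(6-methoxy-3,5-dimethyl-4-oxo-4H-pyran-2-yl)propanal (racemic, in equilibrium with its enol)
Conditions: LiHMDS (2.2 equiv), THF, −78 °C; HCO2Et, −78 → −30 °C; AcOH
Reagents that add atoms: ethyl formate CCOC=O
Why: The CH2 of the 6-ethyl group is the only vinylogous acidic site, so its lithium enolate should undergo a Claisen condensation with ethyl formate (lateral formylation).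

Step 5
Reactants: 7 (E)-3-methylpent-3-en-2-one
Product: 8 (2R,3E)-3-methylpent-3-en-2-ol
Conditions: (S)-2-methyl-CBS-oxazaborolidine (10 mol %), BH3·SMe2, THF, −20 °C; MeOH
Reagents that add atoms: none
Why: Corey–Bakshi–Shibata reduction with the alkenyl group as the large substituent should deliver the (R)-carbinol.

Step 6
Reactants: 6 2-(6-methoxy-3,5-dimethyl-4-oxo-4H-pyran-2-yl)propanal; 8 (2R,3E)-3-methylpent-3-en-2-ol
Product: 9 2-methoxy-3,5-dimethyl-6-[(1E)-1-{[(2S,3E)-3-methylpent-3-en-2-yl]oxy}prop-1-en-2-yl]-4H-pyran-4-one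
Conditions: PPh3, DIAD, THF, 0 °C → rt
Reagents that add atoms: none
Why: Mitsunobu O-alkylation of the acidic vinylogous enol should proceed by SN2 with inversion to the (S)-ether, the enolate reacting in its extended form with the oxygen remote from the pyranone ring oxygen ((E)-enol ether).

Step 7
Reactants: 9 allyl vinyl ether
Product: 10 (2R,3R,4E)-2-(6-methoxy-3,5-dimethyl-4-oxo-4H-pyran-2-yl)-2,3,4-trimethylhex-4-enal
Conditions: PhMe, 120 °C, sealed tube, base-washed glass
Reagents that add atoms: none
Why: Claisen rearrangement through a chair transition state with the carbinol methyl equatorial should relay the (S)-ether carbon into the quaternary carbon (fixed by the (E)-enol ether) and the CH(CH3) centre (fixed by the (E)-alkene), leaving an (E)-trisubstituted alkene.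

Step 8
Reactants: 10 aldehyde
Product: 11 6-[(2S,3R,4E)-1-hydroxy-2,3,4-trimethylhex-4-en-2-yl]-2-methoxy-3,5-dimethyl-4H-pyran-4-one
Conditions: NaBH4, MeOH, 0 °C
Reagents that add atoms: none
Why: Borohydride should reduce the non-enolisable aldehyde much faster than the vinylogous-ester carbonyl of the pyranone.

Step 9
Reactants: 11 neopentyl alcohol
Product: 12 dimethyl(vinyl)silyl ether of 11
Conditions: ClSiMe2(CH=CH2), imidazole, CH2Cl2, 0 °C
Reagents that add atoms: chloro(dimethyl)vinylsilane C=C[Si](C)(C)Cl
Why: Standard silylation of a primary alcohol installs the temporary vinylsilane tether.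

Step 10
Reactants: 12 vinylsilyl ether
Product: 13 2-methoxy-3,5-dimethyl-6-[(5S,6S)-2,2,4,5,6-pentamethyl-2,5,6,7-tetrahydro-1,2-oxasilepin-6-yl]-4H-pyran-4-one
Conditions: Mo(=CHCMe2Ph)(=N-2,6-iPr2C6H3)[OCMe(CF3)2]2 (10 mol %), PhH, 25 → 60 °C
Reagents that add atoms: none
Why: Ring-closing metathesis of the vinylsilane onto the trisubstituted alkene (propene lost) should close the seven-membered alkenylsiloxane, whose ring forces silicon and the CH(CH3) carbon cis on the new trisubstituted double bond.

Step 11
Reactants: 14 propyne; 15 trimethyl(tributylstannyl)silane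
Product: 16 (Z)-trimethyl[2-(tributylstannyl)prop-1-en-1-yl]silane
Conditions: Pd(PPh3)4 (2 mol %), THF, 65 °C, sealed tube
Reagents that add atoms: none
Why: Pd-catalysed silylstannation of a terminal alkyne is a syn addition that places tin on the internal and silicon on the terminal carbon.

Step 12
Reactants: 16 (Z)-silyl stannyl propene
Product: 17 (Z)-(2-iodoprop-1-en-1-yl)trimethylsilane
Conditions: I2, CH2Cl2, 0 °C; aq. Na2S2O3
Reagents that add atoms: iodine II
Why: Iododestannylation is much faster than iododesilylation and goes with retention, so iodine ends cis to silicon.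

Step 13
Reactants: 13 cyclic alkenylsiloxane; 17 (Z)-(2-iodoprop-1-en-1-yl)trimethylsilane
Product: 18 6-[(2S,3R,4Z,6Z)-1-hydroxy-2,3,4,6-tetramethyl-7-(trimethylsilyl)hepta-4,6-dien-2-yl]-2-methoxy-3,5-dimethyl-4H-pyran-4-one
Conditions: Pd(dba)2 (5 mol %), TBAF·3H2O (2 equiv), THF, rt
Reagents that add atoms: none
Why: Fluoride-promoted Hiyama–Denmark coupling of the cyclic siloxane with the alkenyl iodide goes with retention at both partners, giving the (Z,Z)-diene and releasing the tether as the primary alcohol; the unactivated C–SiMe3 bond is not touched.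

Step 14
Reactants: 18 dienyl alcohol
Product: 19 (2R,3R,4Z,6Z)-2-(6-methoxy-3,5-dimethyl-4-oxo-4H-pyran-2-yl)-2,3,4,6-tetramethyl-7-(trimethylsilyl)hepta-4,6-dienal
Conditions: Dess–Martin periodinane, NaHCO3, CH2Cl2, 0 °C → rt
Reagents that add atoms: none
Why: Buffered periodinane oxidation of a primary alcohol to a non-enolisable aldehyde leaves the diene, the silane and the pyranone alone.

Step 15
Reactants: 19 aldehyde
Product: 20 6-[(2Z,4S,5R,6Z,8Z)-2-iodo-4,5,6,8-tetramethyl-9-(trimethylsilyl)nona-2,6,8-trien-4-yl]-2-methoxy-3,5-dimethyl-4H-pyran-4-one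
Conditions: [Ph3PEt]I, n-BuLi, THF; I2, −78 °C; NaHMDS, −78 → −20 °C; then 19, −78 → −20 °C
Reagents that add atoms: (1-iodoethyl)triphenylphosphonium iodide, made in the flask, CC(I)[P+](c1ccccc1)(c1ccccc1)c1ccccc1.[I-]
Why: Stork–Zhao olefination with the α-iodo ethylidene ylide should give the (Z)-2-iodoalkene (iodine cis to the quaternary carbon) by the kinetic cis-oxaphosphetane pathway of unstabilised ylides.

Step 16
Reactants: 20 iodo trienylsilane
Product: 21 6-[(1Z,3Z,5R,6S,7Z)-1,8-diiodo-2,4,5,6-tetramethylnona-1,3,7-trien-6-yl]-2-methoxy-3,5-dimethyl-4H-pyran-4-one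
Conditions: NIS, 2,6-lutidine, MeCN–ClCH2CN, 0 °C, dark
Reagents that add atoms: N-iodosuccinimide O=C1CCC(=O)N1I
Why: Ipso-iododesilylation of the alkenylsilane via the β-silyl cation goes with retention, so the (Z,Z)-dienyl iodide should result.

Step 17
Reactants: 21 bis(alkenyl iodide)
Product: 24 2-methoxy-3,5-dimethyl-6-[(1R,6R,7S,8R)-1,3,5,7,8-pentamethylbicyclo[4.2.0]octa-2,4-dien-7-yl]-4H-pyran-4-one, via vinylstannane 22 (not isolated), via cyclooctatriene 23 (not isolated)
Conditions: Pd2(dba)3 (10 mol %), AsPh3 (40 mol %), Me3SnSnMe3 (1.05 equiv, slow addition), NMP (2 mM), 45–50 °C, dark, Ar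
Reagents that add atoms: none
Why: Pd(0) inserts into the less hindered dienyl C–I bond and hexamethylditin turns it into vinylstannane 22, whose remaining α-methylvinyl iodide then undergoes oxidative addition, intramolecular Sn-to-Pd transmetallation and reductive elimination (Stille–Kelly ring closure; closest types are intramolecular alkenyl–alkenyl Stille couplings and Stille/8π–6π cascades). The reductive elimination closes the eight-membered ring at the sp2–sp2 bond between the diene =CH terminus and the C(CH3)= carbon, giving the all-cis cycloocta-1,3,5-triene 23, which only a (Z,Z,Z) precursor can reach. Triene 23 then undergoes thermal 6π disrotatory electrocyclisation across the ring, forming the bond between the methyl-bearing triene terminus and the CH terminus and so the cyclobutane and the cyclohexadiene at once. Disrotation enforces the cis ring fusion, and the two pre-set sp3 centres should choose the face: the favoured mode leaves the two cyclobutane methyl groups on the convex face and puts only the flat pyranone and an H under the diene, whereas the other mode pushes both methyl groups into the concave face. The selectivities needed are ring closure over oligomerisation (high dilution, slow ditin addition), retention of the three Z alkenes (mild, dark) and no retro-8π opening of 23, which would racemise it (temperature kept at or below 50 °C).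

Step 18
Reactants: 24 bicyclo[4.2.0]octadiene
Product: 25 2-methoxy-3,5-dimethyl-6-[(1S,2R,3S,4R,5R,6R)-1,3,4,5,10-pentamethyl-7,8-dioxatricyclo[4.2.2.0^2,5]dec-9-en-3-yl]-4H-pyran-4-one (target, CNP0183511.1)
Conditions: O2, methylene blue (cat.), visible light, CH2Cl2, 0 °C
Reagents that add atoms: dioxygen O=O
Why: [4+2] Cycloaddition of singlet oxygen to the s-cis cyclohexadiene from the convex face, anti to the cyclobutane, should set both O-bearing bridgeheads and leave the trisubstituted alkene of the target.

**Compound list**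

1 | methyl 2-methyl-3-oxopentanoate | CCC(=O)C(C)C(=O)OC | starting material
2 | N-methoxy-N-methylpropanamide | CCC(=O)N(C)OC | starting material
3 | methyl 2,4-dimethyl-3,5-dioxoheptanoate (stereoisomer/enol mixture) | CCC(=O)C(C)C(=O)C(C)C(=O)OC | intermediate
4 | 6-ethyl-4-hydroxy-3,5-dimethyl-2H-pyran-2-one | CCc1oc(=O)c(C)c(O)c1C | intermediate
5 | 2-ethyl-6-methoxy-3,5-dimethyl-4H-pyran-4-one | CCc1oc(OC)c(C)c(=O)c1C | intermediate
6 | 2-(6-methoxy-3,5-dimethyl-4-oxo-4H-pyran-2-yl)propanal (racemic, enolisable) | COc1oc(C(C)C=O)c(C)c(=O)c1C | intermediate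
7 | (E)-3-methylpent-3-en-2-one | C/C=C(\C)C(C)=O | starting material
8 | (2R,3E)-3-methylpent-3-en-2-ol | C/C=C(\C)[C@@H](C)O | intermediate
9 | (E)-enol ether of 6 with the (2S,3E)-3-methylpent-3-en-2-yl group | COc1oc(/C(C)=C/O[C@@H](C)/C(C)=C/C)c(C)c(=O)c1C | intermediate
10 | (2R,3R,4E)-2-(pyranonyl)-2,3,4-trimethylhex-4-enal | COc1oc([C@](C)(C=O)[C@H](C)/C(C)=C/C)c(C)c(=O)c1C | intermediate
11 | (2S,3R,4E)-2-(pyranonyl)-2,3,4-trimethylhex-4-en-1-ol | COc1oc([C@](C)(CO)[C@H](C)/C(C)=C/C)c(C)c(=O)c1C | intermediate
12 | dimethyl(vinyl)silyl ether of 11 | COc1oc([C@](C)(CO[Si](C)(C)C=C)[C@H](C)/C(C)=C/C)c(C)c(=O)c1C | intermediate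
13 | (5S,6S)-2,2,4,5,6-pentamethyl-6-(pyranonyl)-2,5,6,7-tetrahydro-1,2-oxasilepine | COc1oc([C@]2(C)CO[Si](C)(C)C=C(C)[C@H]2C)c(C)c(=O)c1C | intermediate
14 | propyne | CC#C | starting material
15 | trimethyl(tributylstannyl)silane | CCCC[Sn](CCCC)(CCCC)[Si](C)(C)C | starting material
16 | (Z)-trimethyl[2-(tributylstannyl)prop-1-en-1-yl]silane | C/C(=C/[Si](C)(C)C)[Sn](CCCC)(CCCC)CCCC | intermediate
17 | (Z)-(2-iodoprop-1-en-1-yl)trimethylsilane | C/C(I)=C/[Si](C)(C)C | intermediate
18 | (2S,3R,4Z,6Z)-2-(pyranonyl)-2,3,4,6-tetramethyl-7-(trimethylsilyl)hepta-4,6-dien-1-ol | COc1oc([C@](C)(CO)[C@H](C)/C(C)=C\C(C)=C/[Si](C)(C)C)c(C)c(=O)c1C | intermediate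
19 | (2R,3R,4Z,6Z)-2-(pyranonyl)-2,3,4,6-tetramethyl-7-(trimethylsilyl)hepta-4,6-dienal | COc1oc([C@](C)(C=O)[C@H](C)/C(C)=C\C(C)=C/[Si](C)(C)C)c(C)c(=O)c1C | intermediate
20 | (2Z,4S,5R,6Z,8Z)-2-iodo-4,5,6,8-tetramethyl-4-(pyranonyl)-9-(trimethylsilyl)nona-2,6,8-triene | COc1oc([C@](C)(/C=C(/C)I)[C@H](C)/C(C)=C\C(C)=C/[Si](C)(C)C)c(C)c(=O)c1C | intermediate
21 | (1Z,3Z,5R,6S,7Z)-1,8-diiodo-2,4,5,6-tetramethyl-6-(pyranonyl)nona-1,3,7-triene | COc1oc([C@](C)(/C=C(/C)I)[C@H](C)/C(C)=C\C(C)=C/I)c(C)c(=O)c1C | intermediate
22 | (1Z,3Z,5R,6S,7Z)-8-iodo-2,4,5,6-tetramethyl-6-(pyranonyl)-1-(trimethylstannyl)nona-1,3,7-triene (not isolated) | COc1oc([C@](C)(/C=C(/C)I)[C@H](C)/C(C)=C\C(C)=C/[Sn](C)(C)C)c(C)c(=O)c1C | intermediate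
23 | (1R,2Z,4Z,6Z,8R)-1,3,5,7,8-pentamethyl-1-(pyranonyl)cycloocta-2,4,6-triene (not isolated) | COc1oc([C@@]2(C)[C@H](C)/C(C)=C\C(C)=C/C(C)=C\2)c(C)c(=O)c1C | intermediate
24 | (1R,6R,7S,8R)-1,3,5,7,8-pentamethyl-7-(pyranonyl)bicyclo[4.2.0]octa-2,4-diene | COc1oc([C@@]2(C)[C@H](C)[C@@]3(C)C=C(C)C=C(C)[C@@H]23)c(C)c(=O)c1C | intermediate
25 | target endoperoxide CNP0183511.1 | COc1oc([C@@]2(C)[C@H](C)[C@@]3(C)[C@@H]4OO[C@@](C)(C=C4C)[C@@H]23)c(C)c(=O)c1C | target

("pyranonyl" = 6-methoxy-3,5-dimethyl-4-oxo-4H-pyran-2-yl.)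

**Count**

Total steps: 18. Longest linear sequence: 15 (steps 1–4, 6–10, 13–18).

**Steps most likely to fail, with fallbacks**

Step 17. The ditin may stannylate both iodides, or the mono-stannane may couple between molecules, so that oligomers form instead of the eight-membered ring. In addition the disrotatory closure could take the other sense, and heating could open 23 to the achiral tetraene. The fallback sets out from 18 and returns at 24, and makes the stannane a defined, purified compound. Iododesilylation of 18 (NIS, MeCN, 0 °C) should give the (2S,3R,4Z,6Z)-7-iodo dienol F1. Pd(PPh3)4 and Me3SnSnMe3 then give the 7-(trimethylstannyl) dienol F2, and Dess–Martin oxidation gives the stannyl dienal F3. Zhao olefination of F3 gives 22, this time isolated. Pure 22 is cyclised with stoichiometric copper(I) thiophene-2-carboxylate in NMP at room temperature under high dilution (no palladium, no ditin in the ring-closing flask), giving 23 and then 24. Should the epimeric ring fusion form, gentle warming equilibrates the two bicycles through 23.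

Step 10. The molybdenum alkylidene may fail to engage the hindered trisubstituted alkene (homodimerisation at the vinylsilane, or no reaction), or be consumed by the pyranone carbonyl. The fallback sets out from 11 and returns at 18, with a boronate tether and a ruthenium carbene. Transesterification of 11 with dibutyl vinylboronate and ring-closing metathesis with (H2IMes)(PCy3)Cl2Ru=CHPh in CH2Cl2 at 40 °C should give the cyclic alkenylboronic half-ester F4. Suzuki coupling of F4 with 17 (Pd(PPh3)4, aq. K3PO4, THF) then gives 18 without fluoride.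

Step 7. A mixed enol-ether geometry carried into the rearrangement, partial ionisation of the allylic C–O bond, or a boat pathway at 120 °C would erode the configuration at the quaternary carbon. The fallback sets out from 5 and 7 and returns at 11, and never breaks the carbinol C–O bond before the [3,3] step. Reduction of 7 with the (R)-CBS catalyst gives the (2S,3E)-alcohol F5, and carbonyldiimidazole converts it into the imidazole-1-carboxylate F6. The lateral lithium enolate of 5 (LiHMDS, 2.1 equiv) is C-acylated by F6 to the 2-(pyranonyl)propanoate ester F7. Ireland–Claisen rearrangement (KHMDS, TMSCl, PhMe, −78 → 60 °C), through the internally chelated enolate with the pyranone cis to the silyloxy group, gives the (2R,3R,4E)-acid F8. Reduction through the mixed anhydride (i-BuOCOCl, N-methylmorpholine; NaBH4, THF–H2O, 0 °C) gives 11.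

**Further compounds**

F1 | step 17 | (2S,3R,4Z,6Z)-7-iodo-2-(pyranonyl)-2,3,4,6-tetramethylhepta-4,6-dien-1-ol | COc1oc([C@](C)(CO)[C@H](C)/C(C)=C\C(C)=C/I)c(C)c(=O)c1C
F2 | step 17 | (2S,3R,4Z,6Z)-2-(pyranonyl)-2,3,4,6-tetramethyl-7-(trimethylstannyl)hepta-4,6-dien-1-ol | COc1oc([C@](C)(CO)[C@H](C)/C(C)=C\C(C)=C/[Sn](C)(C)C)c(C)c(=O)c1C
F3 | step 17 | (2R,3R,4Z,6Z)-2-(pyranonyl)-2,3,4,6-tetramethyl-7-(trimethylstannyl)hepta-4,6-dienal | COc1oc([C@](C)(C=O)[C@H](C)/C(C)=C\C(C)=C/[Sn](C)(C)C)c(C)c(=O)c1C
F4 | step 10 | (5R,6S)-2-hydroxy-4,5,6-trimethyl-6-(pyranonyl)-2,5,6,7-tetrahydro-1,2-oxaborepine | COc1oc([C@]2(C)COB(O)C=C(C)[C@H]2C)c(C)c(=O)c1C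
F5 | step 7 | (2S,3E)-3-methylpent-3-en-2-ol | C/C=C(\C)[C@H](C)O
F6 | step 7 | (2S,3E)-3-methylpent-3-en-2-yl 1H-imidazole-1-carboxylate | C/C=C(\C)[C@H](C)OC(=O)n1ccnc1
F7 | step 7 | (2S,3E)-3-methylpent-3-en-2-yl 2-(pyranonyl)propanoate (epimers at C2) | COc1oc(C(C)C(=O)O[C@@H](C)/C(C)=C/C)c(C)c(=O)c1C
F8 | step 7 | (2R,3R,4E)-2-(pyranonyl)-2,3,4-trimethylhex-4-enoic acid | COc1oc([C@](C)(C(=O)O)[C@H](C)/C(C)=C/C)c(C)c(=O)c1C
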